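**Retrosynthetic overview**
1. The target comes from its 7-O-MOM ether by acetal cleavage; the C6–prenyl bond is disconnected last.
2. The C6–prenyl bond is made by a proposed new Ir-catalysed C6–H prenylation with 3-methylbuta-1,2-diene, directed by a removable 5-O-phosphinite, on the complete isoflavone core.
3. The pyranone C ring comes from a deoxybenzoin plus one carbon from DMF; the deoxybenzoin comes from phloroglucinol and 2,3,4-trimethoxyphenylacetic acid (Friedel–Crafts acylation).
4. Ring order: rings A and B are bought, ring C is closed in step 2, and the prenyl group is attached afterwards.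

Assumption: the target has no stereocentre and no stereogenic double bond (the prenyl alkene carries two identical methyls, the C3–aryl axis rotates freely), so "single enantiomer" is taken to mean the one achiral compound drawn and no SMILES needs stereodescriptors.

**Route**

Step 1
Reactants: 1 phloroglucinol; 2 2-(2,3,4-trimethoxyphenyl)acetic acid
Product: 3 1-(2,4,6-trihydroxyphenyl)-2-(2,3,4-trimethoxyphenyl)ethan-1-one
Conditions: BF3·OEt2 (neat, promoter), 85 °C, 2 h; aq. NaOAc
Reagents that add atoms: none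
Why: Friedel–Crafts (Houben–Hoesch-type) C-acylation of the very electron-rich phloroglucinol by the BF3-activated arylacetic acid gives one deoxybenzoin because all three ring positions are equivalent.

Step 2
Reactants: 3 1-(2,4,6-trihydroxyphenyl)-2-(2,3,4-trimethoxyphenyl)ethan-1-one
Product: 4 5,7-dihydroxy-3-(2,3,4-trimethoxyphenyl)-4H-chromen-4-one
Conditions: DMF, BF3·OEt2, then MsCl, 70 °C, 2 h; aq. work-up
Reagents that add atoms: N,N-dimethylformamide, CN(C)C=O
Why: Vilsmeier-type one-carbon formylation of the activated CH2 and cyclodehydration onto either of the two equivalent ortho-OH groups closes the pyranone ring (deoxybenzoin route to isoflavones).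

Step 3
Reactants: 4 5,7-dihydroxy-3-(2,3,4-trimethoxyphenyl)-4H-chromen-4-one
Product: 5 5-hydroxy-7-(methoxymethoxy)-3-(2,3,4-trimethoxyphenyl)-4H-chromen-4-one
Conditions: MOMCl (1.1 equiv), K2CO3, acetone, 0 °C to rt
Reagents that add atoms: chloromethyl methyl ether, COCCl
Why: Williamson-type O-alkylation occurs only at the acidic, unhindered 7-OH because the 5-OH is held in a hydrogen bond to the C4 carbonyl (standard selective 7-O-protection of 5,7-dihydroxyflavonoids).

Step 4
Reactants: 5 5-hydroxy-7-(methoxymethoxy)-3-(2,3,4-trimethoxyphenyl)-4H-chromen-4-one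
Product: 6 5-[di(propan-2-yl)phosphanyloxy]-7-(methoxymethoxy)-3-(2,3,4-trimethoxyphenyl)-4H-chromen-4-one
Conditions: iPr2PCl (1.1 equiv), Et3N, DMAP (cat.), PhMe, 60 °C, Ar; filter, concentrate, use crude
Reagents that add atoms: chlorodi(propan-2-yl)phosphane, CC(C)P(Cl)C(C)C
Why: O-phosphinylation of a phenol with a chlorophosphine and amine base (standard aryl phosphinite synthesis) puts a P(III) donor on the only free OH, two bonds away from C6.

Step 5
Reactants: 6 5-[di(propan-2-yl)phosphanyloxy]-7-(methoxymethoxy)-3-(2,3,4-trimethoxyphenyl)-4H-chromen-4-one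
Product: 8 5-hydroxy-7-(methoxymethoxy)-6-(3-methylbut-2-en-1-yl)-3-(2,3,4-trimethoxyphenyl)-4H-chromen-4-one, via C6-prenylated aryl phosphinite 7 (not isolated)
Conditions: [Ir(cod)2]BArF4 (5 mol %), rac-BINAP (5 mol %), 3-methylbuta-1,2-diene (4 equiv), PhMe, 90 °C, sealed tube; then MeOH, Et3N (cat.), 50 °C
Reagents that add atoms: 3-methylbuta-1,2-diene, CC(C)=C=C
Why: Proposed new method: phosphinite-directed Ir(I)-catalysed ortho-C–H prenylation of a phenol with 1,1-dimethylallene, in which the P-bound cationic Ir can reach only C6–H (five-membered Ir–P–O–C5–C6 iridacycle, C4a being quaternary and C8–H para to O5), C–H oxidative addition gives an aryl–Ir(III) hydride, hydrometallation of the allene puts H on its central carbon to give a 1,1-dimethyl-π-allyl, C–C reductive elimination at the unsubstituted allyl terminus gives the linear prenyl group, and methanolysis of the P–O bond then frees the 5-OH; the closest known reaction types are amide-directed Ir-catalysed C–H prenylation of arenes with 1,1-dimethylallene and Rh/Ir ortho-C–H functionalisation of aryl phosphinites by cyclometallation.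

Step 6
Reactants: 8 5-hydroxy-7-(methoxymethoxy)-6-(3-methylbut-2-en-1-yl)-3-(2,3,4-trimethoxyphenyl)-4H-chromen-4-one
Product: 9 5,7-dihydroxy-6-(3-methylbut-2-en-1-yl)-3-(2,3,4-trimethoxyphenyl)-4H-chromen-4-one
Conditions: 3 M HCl, MeOH, 40 °C, 2 h
Reagents that add atoms: none
Why: Acid-catalysed acetal exchange (MOM ether methanolysis) frees the 7-OH, and short mild conditions are used because ortho-prenylphenols can cyclise to 2,2-dimethylchromans in stronger acid.

**Compound list**
1 | phloroglucinol (benzene-1,3,5-triol) | Oc1cc(O)cc(O)c1 | starting material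
2 | 2-(2,3,4-trimethoxyphenyl)acetic acid | COc1ccc(CC(=O)O)c(OC)c1OC | starting material
3 | 1-(2,4,6-trihydroxyphenyl)-2-(2,3,4-trimethoxyphenyl)ethan-1-one | COc1ccc(CC(=O)c2c(O)cc(O)cc2O)c(OC)c1OC | intermediate
4 | 5,7-dihydroxy-3-(2,3,4-trimethoxyphenyl)-4H-chromen-4-one | COc1ccc(-c2coc3cc(O)cc(O)c3c2=O)c(OC)c1OC | intermediate
5 | 5-hydroxy-7-(methoxymethoxy)-3-(2,3,4-trimethoxyphenyl)-4H-chromen-4-one | COc1ccc(-c2coc3cc(OCOC)cc(O)c3c2=O)c(OC)c1OC | intermediate
6 | 5-[di(propan-2-yl)phosphanyloxy]-7-(methoxymethoxy)-3-(2,3,4-trimethoxyphenyl)-4H-chromen-4-one | COc1ccc(-c2coc3cc(OCOC)cc(OP(C(C)C)C(C)C)c3c2=O)c(OC)c1OC | intermediate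
7 | 5-[di(propan-2-yl)phosphanyloxy]-7-(methoxymethoxy)-6-(3-methylbut-2-en-1-yl)-3-(2,3,4-trimethoxyphenyl)-4H-chromen-4-one | COc1ccc(-c2coc3cc(OCOC)c(CC=C(C)C)c(OP(C(C)C)C(C)C)c3c2=O)c(OC)c1OC | intermediate (not isolated)
8 | 5-hydroxy-7-(methoxymethoxy)-6-(3-methylbut-2-en-1-yl)-3-(2,3,4-trimethoxyphenyl)-4H-chromen-4-one | COc1ccc(-c2coc3cc(OCOC)c(CC=C(C)C)c(O)c3c2=O)c(OC)c1OC | intermediate
9 | 5,7-dihydroxy-6-(3-methylbut-2-en-1-yl)-3-(2,3,4-trimethoxyphenyl)-4H-chromen-4-one | COc1ccc(-c2coc3cc(O)c(CC=C(C)C)c(O)c3c2=O)c(OC)c1OC | target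

**Totals**
Total step count: 6. Longest linear sequence: 6 steps (1 and 2 to 9).

**Three steps most likely to fail**

Step 5 (the proposed new C–H prenylation). The main risks are catalyst sequestration by the chromone carbonyl or by several phosphinite ligands, allene oligomerisation, and ketone-directed reaction at C6' of ring B. The fallback uses known chemistry only, sets out from 5 and comes back at 8. Compound 5 is O-allylated at the chelated 5-OH (allyl bromide, K2CO3, DMF, 60 °C) to give 7-(methoxymethoxy)-5-(prop-2-en-1-yloxy)-3-(2,3,4-trimethoxyphenyl)-4H-chromen-4-one F1. Aromatic Claisen rearrangement (N,N-diethylaniline, 200 °C) can deliver the allyl group only to C6, the single free ortho position of O5, and gives 5-hydroxy-7-(methoxymethoxy)-6-(prop-2-en-1-yl)-3-(2,3,4-trimethoxyphenyl)-4H-chromen-4-one F2. Olefin cross-metathesis with 2-methylbut-2-ene (Grubbs second-generation catalyst, CH2Cl2, 40 °C) turns allyl into prenyl and gives 8, which goes on to step 6.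

Step 4 (phosphinite on the hindered, hydrogen-bonded 5-OH). The P–O bond may form slowly, and the product is sensitive to air and moisture. The fallback drops the tether, sets out from 5 and comes back at 8. Electrophilic iodination with benzyltrimethylammonium dichloroiodate and CaCO3 (CH2Cl2–MeOH, rt), which on 5-hydroxy-7-alkoxy chromones goes ortho to the free chelated OH, gives 5-hydroxy-6-iodo-7-(methoxymethoxy)-3-(2,3,4-trimethoxyphenyl)-4H-chromen-4-one F3. Competing iodination of the electron-rich ring B is the thing to watch here. Suzuki–Miyaura coupling of the iodide with 3-methylbut-2-en-1-ylboronic acid pinacol ester (Pd with a bulky biarylphosphine for linear selectivity, K3PO4, THF–water, 60 °C) gives 8.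

Step 6 (acidic MOM removal next to a prenyl group flanked by two OH groups). The risk is cyclisation to a dimethylchroman. The fallback avoids acid altogether by carrying a fluoride-labile silyl ether, uses known chemistry, sets out from 4 and comes back at 9. Selective 7-O-silylation of 4 (TIPSCl, imidazole, DMF, 0 °C) gives 5-hydroxy-7-[tri(propan-2-yl)silyloxy]-3-(2,3,4-trimethoxyphenyl)-4H-chromen-4-one F4. Mitsunobu O-allylation of the 5-OH (allyl alcohol, PPh3, DIAD, THF) gives 5-(prop-2-en-1-yloxy)-7-[tri(propan-2-yl)silyloxy]-3-(2,3,4-trimethoxyphenyl)-4H-chromen-4-one F5. Claisen rearrangement (N,N-diethylaniline, 200 °C) gives 5-hydroxy-6-(prop-2-en-1-yl)-7-[tri(propan-2-yl)silyloxy]-3-(2,3,4-trimethoxyphenyl)-4H-chromen-4-one F6. Cross-metathesis with 2-methylbut-2-ene (Grubbs second-generation catalyst) gives 5-hydroxy-6-(3-methylbut-2-en-1-yl)-7-[tri(propan-2-yl)silyloxy]-3-(2,3,4-trimethoxyphenyl)-4H-chromen-4-one F7. Desilylation with TBAF buffered with AcOH (THF, 0 °C) gives 9.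

**Further compounds**
F1 | step 5 | 7-(methoxymethoxy)-5-(prop-2-en-1-yloxy)-3-(2,3,4-trimethoxyphenyl)-4H-chromen-4-one | COc1ccc(-c2coc3cc(OCOC)cc(OCC=C)c3c2=O)c(OC)c1OC
F2 | step 5 | 5-hydroxy-7-(methoxymethoxy)-6-(prop-2-en-1-yl)-3-(2,3,4-trimethoxyphenyl)-4H-chromen-4-one | COc1ccc(-c2coc3cc(OCOC)c(CC=C)c(O)c3c2=O)c(OC)c1OC
F3 | step 4 | 5-hydroxy-6-iodo-7-(methoxymethoxy)-3-(2,3,4-trimethoxyphenyl)-4H-chromen-4-one | COc1ccc(-c2coc3cc(OCOC)c(I)c(O)c3c2=O)c(OC)c1OC
F4 | step 6 | 5-hydroxy-7-[tri(propan-2-yl)silyloxy]-3-(2,3,4-trimethoxyphenyl)-4H-chromen-4-one | COc1ccc(-c2coc3cc(O[Si](C(C)C)(C(C)C)C(C)C)cc(O)c3c2=O)c(OC)c1OC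
F5 | step 6 | 5-(prop-2-en-1-yloxy)-7-[tri(propan-2-yl)silyloxy]-3-(2,3,4-trimethoxyphenyl)-4H-chromen-4-one | COc1ccc(-c2coc3cc(O[Si](C(C)C)(C(C)C)C(C)C)cc(OCC=C)c3c2=O)c(OC)c1OC
F6 | step 6 | 5-hydroxy-6-(prop-2-en-1-yl)-7-[tri(propan-2-yl)silyloxy]-3-(2,3,4-trimethoxyphenyl)-4H-chromen-4-one | COc1ccc(-c2coc3cc(O[Si](C(C)C)(C(C)C)C(C)C)c(CC=C)c(O)c3c2=O)c(OC)c1OC
F7 | step 6 | 5-hydroxy-6-(3-methylbut-2-en-1-yl)-7-[tri(propan-2-yl)silyloxy]-3-(2,3,4-trimethoxyphenyl)-4H-chromen-4-one | COc1ccc(-c2coc3cc(O[Si](C(C)C)(C(C)C)C(C)C)c(CC=C(C)C)c(O)c3c2=O)c(OC)c1OC
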